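The target is the 7''-O-prenyl ether of a 3',8''-linked biapigenin. Everything rests on removing both C5 oxygens. Each sits on ring A peri to a C4 carbonyl, so in a 5,5''-dideoxy biflavone each C5–H is the one C–H that a carbonyl-bound ruthenium can reach. One operation then forms both C5–O bonds. Leaving O5 out also fixes the regiochemistry: the ketone that becomes ring A of the prenylated flavone then offers just one phenol next to its acyl group, so ring C cannot form the 6-substituted isomer. The precursor carries mesylates on O7, O4' and O4''' and a free 7''-OH, which trifluoroacetic anhydride masks in the flask and the work-up releases for prenylation.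

Key step: step 12

Remarks on the chemistry
- Locants: flavone 1 has unprimed rings A and C and a primed ring B. Flavone 2, the prenylated one, has double-primed rings A and C and a triple-primed ring B. "Amentoflavone" means 3',8''-biapigenin.
- Assumption: the target string defines no configuration at the 3',8'' axis, so the axis is not controlled and no stereocentre has to be set.
- Assumption: the three O-benzyl building blocks are taken as catalogue compounds; each would otherwise cost one benzylation (BnBr, K2CO3) of the parent phenol.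
- The two flavones are finished separately and joined afterwards. A biaryl that holds both an acetyl and a formyl group would condense with itself under chalcone-forming conditions.
- O7'' carries no isolated carboxylate cap. These mesylates are esters of acidic phenols and have α-hydrogens, so carbonate in methanol could strip them about as fast as it removes a hindered ester. A trifluoroacetate made in the flask falls off at neutral pH, which also saves two steps.
- O4' carries a sulfonate and not an acyl group, because an acyl group there could migrate across the axis to the neighbouring 7''-phenoxide during prenylation.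

Step 1
Reactants: 1 2,4-dihydroxyacetophenone
Product: 2 1-(2,4-dihydroxy-3-iodophenyl)ethanone
Conditions: I2 (0.4 equiv), HIO3 (0.2 equiv), EtOH–H2O, rt to 40 °C
Reagents that add atoms: iodine, II; iodic acid, OI(=O)=O
Why: Electrophilic aromatic iodination with I2/HIO3 is known to take C3 of resacetophenone, the carbon ortho to both hydroxyls, and the exact iodine charge (all iodide is re-oxidised) holds back a second iodination at C5.

Step 2
Reactants: 2 1-(2,4-dihydroxy-3-iodophenyl)ethanone
Product: 3 1-(2-hydroxy-3-iodo-4-isopropoxyphenyl)ethanone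
Conditions: 2-bromopropane (1.3 equiv), K2CO3 (1.2 equiv), DMF, 50 °C
Reagents that add atoms: 2-bromopropane, CC(C)Br
Why: Williamson etherification takes only the 4-OH because the 2-OH is tied to the acetyl oxygen by a hydrogen bond and is much less acidic, a selectivity that is routine for resacetophenones.

Step 3
Reactants: 3 1-(2-hydroxy-3-iodo-4-isopropoxyphenyl)ethanone; 4 p-(benzyloxy)benzaldehyde
Product: 5 (E)-3-[4-(benzyloxy)phenyl]-1-(2-hydroxy-3-iodo-4-isopropoxyphenyl)prop-2-en-1-one
Conditions: KOH (50% aq), EtOH, rt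
Reagents that add atoms: none
Why: Claisen–Schmidt condensation of a methyl ketone with a non-enolisable aldehyde, in which E1cB loss of water gives the conjugated E-alkene under thermodynamic control while the ethers and the aryl iodide ignore aqueous KOH.

Step 4
Reactants: 5 (E)-3-[4-(benzyloxy)phenyl]-1-(2-hydroxy-3-iodo-4-isopropoxyphenyl)prop-2-en-1-one
Product: 6 4'-benzyloxy-8-iodo-7-isopropoxyflavone
Conditions: I2 (10 mol %), DMSO, 120 °C
Reagents that add atoms: none
Why: Iodine-catalysed oxidative cyclisation of a 2'-hydroxychalcone (oxa-Michael addition, then dehydrogenation with DMSO as terminal oxidant) is the standard flavone synthesis, and because the ketone ring has only one ortho hydroxyl the iodine must end at C8.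

Step 5
Reactants: 7 1-[4-(benzyloxy)-2-hydroxyphenyl]ethanone; 8 4-(benzyloxy)-3-bromobenzaldehyde
Product: 9 (E)-3-[4-(benzyloxy)-3-bromophenyl]-1-[4-(benzyloxy)-2-hydroxyphenyl]prop-2-en-1-one
Conditions: KOH (50% aq), EtOH, rt
Reagents that add atoms: none
Why: Claisen–Schmidt condensation as in step 3, giving the E-chalcone by thermodynamically controlled dehydration with the benzyl ethers and the aryl bromide untouched.

Step 6
Reactants: 9 (E)-3-[4-(benzyloxy)-3-bromophenyl]-1-[4-(benzyloxy)-2-hydroxyphenyl]prop-2-en-1-one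
Product: 10 7,4'-bis(benzyloxy)-3'-bromoflavone
Conditions: I2 (10 mol %), DMSO, 120 °C
Reagents that add atoms: none
Why: The same iodine-catalysed oxidative cyclisation of a 2'-hydroxychalcone closes ring C of flavone 1, and the catalytic iodine charge leaves no room for ring iodination.

Step 7
Reactants: 10 7,4'-bis(benzyloxy)-3'-bromoflavone
Product: 11 7,4'-bis(benzyloxy)-3'-(4,4,5,5-tetramethyl-1,3,2-dioxaborolan-2-yl)flavone
Conditions: B2pin2 (1.3 equiv), PdCl2(dppf) (5 mol %), KOAc (3 equiv), 1,4-dioxane, 90 °C
Reagents that add atoms: bis(pinacolato)diboron, CC1(C)OB(OC1(C)C)B1OC(C)(C)C(C)(C)O1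
Why: Miyaura borylation (oxidative addition of zerovalent palladium into C–Br, acetate-assisted transmetalation with B2pin2, reductive elimination) is established for 3'-haloflavones, and KOAc is too weak a base to start homocoupling or to harm the pyranone.

Step 8
Reactants: 6 4'-benzyloxy-8-iodo-7-isopropoxyflavone; 11 7,4'-bis(benzyloxy)-3'-(4,4,5,5-tetramethyl-1,3,2-dioxaborolan-2-yl)flavone
Product: 12 7,4',4'''-tri-O-benzyl-7''-O-isopropyl-5,5''-dideoxyamentoflavone
Conditions: Pd(OAc)2 (5 mol %), SPhos (10 mol %), K3PO4 (3 equiv), toluene–H2O 10:1, 95 °C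
Reagents that add atoms: none
Why: Suzuki–Miyaura coupling of an 8-iodoflavone with a flavone 3'-boronate is a known way to the 3',8'' axis, the C–I bond adds readily to zerovalent palladium, and the bulky electron-rich SPhos ligand is chosen to drive transmetalation and reductive elimination at a biaryl with three ortho substituents.

Step 9
Reactants: 12 7,4',4'''-tri-O-benzyl-7''-O-isopropyl-5,5''-dideoxyamentoflavone
Product: 13 7''-O-isopropyl-5,5''-dideoxyamentoflavone (7-OH, 4'-OH and 4'''-OH free)
Conditions: H2 (1 atm), 10% Pd/C, THF–MeOH, rt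
Reagents that add atoms: none
Why: Catalytic hydrogenolysis removes the three benzyl aryl ethers while the secondary alkyl ether on O7'' is inert, and the conjugated C2–C3 bonds of flavones normally survive at atmospheric pressure if the reaction is stopped after the calculated uptake.

Step 10
Reactants: 13 7''-O-isopropyl-5,5''-dideoxyamentoflavone
Product: 14 7''-O-isopropyl-5,5''-dideoxyamentoflavone 7,4',4'''-trimesylate
Conditions: MsCl (4.5 equiv), Et3N (6 equiv), CH2Cl2–THF, 0 °C to rt
Reagents that add atoms: methanesulfonyl chloride, CS(=O)(=O)Cl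
Why: O-Sulfonylation of phenols with a small electrophile also reaches the hindered O4' and installs caps that are inert to acid, Lewis acid and oxidant and that withdraw electrons from all three rings.

Step 11
Reactants: 14 7''-O-isopropyl-5,5''-dideoxyamentoflavone 7,4',4'''-trimesylate
Product: 15 5,5''-dideoxyamentoflavone 7,4',4'''-trimesylate (7''-OH free)
Conditions: BCl3 (6 equiv), CH2Cl2, 0 °C to rt; then H2O
Reagents that add atoms: none
Why: Lewis-acid dealkylation of an isopropyl aryl ether by BCl3 runs through a secondary, carbocation-like C–O cleavage that aryl mesylates and pyranones do not undergo, and the excess reagent allows for the boron taken up by the two carbonyl groups.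

Step 12
Reactants: 15 5,5''-dideoxyamentoflavone 7,4',4'''-trimesylate (7''-OH free)
Product: 18 amentoflavone 7,4',4'''-trimesylate (5-OH 5''-OH 7''-OH free), via mono(trifluoroacetate) 16 (not isolated), via tris(trifluoroacetate) 17 (not isolated)
Conditions: (CF3CO)2O–CF3CO2H 1:2, 40 °C, 1 h; then [RuCl2(p-cymene)]2 (10 mol %), PhI(OCOCF3)2 (5 equiv), 80 °C, sealed tube; evaporation, then THF–pH 7 phosphate buffer, rt
Reagents that add atoms: [bis(trifluoroacetoxy)iodo]benzene, O=C(OI(OC(=O)C(F)(F)F)c1ccccc1)C(F)(F)F (both C5 oxygens, and the C5 ester groups of 17); trifluoroacetic anhydride, O=C(OC(=O)C(F)(F)F)C(F)(F)F (the O7'' acyl group of 16 and 17, lost on work-up)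
Why: Trifluoroacetic anhydride first esterifies the only free phenol, so the oxidant meets no oxidisable hydroxyl, by the same device that later shields each new C5 oxygen. Chloride–trifluoroacetate exchange gives Ru(OCOCF3)2(p-cymene); each C4 carbonyl binds this divalent ruthenium, a trifluoroacetate ligand takes the peri proton in a concerted metalation–deprotonation, and the five-membered ruthenacycle (Ru, O, C4, C4a, C5) is oxidised by the trivalent iodine reagent to tetravalent ruthenium, from which C–O reductive elimination releases the aryl trifluoroacetate. The closest known reaction type is the ruthenium-catalysed ketone-directed ortho C–H hydroxylation of aryl ketones, which has been shown at C5 of chromones and flavones and here only has to run twice in one molecule. No ring is closed and no stereocentre is made. The step needs site selectivity, and the substrate secures it: C3–H would require a four-membered metallacycle, the ring B hydrogens are out of reach, the second ortho position of each ketone (C8a) bears O1 so that no further oxygenation can follow, and sulfonates and trifluoroacetates are too weakly basic to direct while they keep every ring electron-poor towards the oxidant. Neutral aqueous work-up hydrolyses the three trifluoroacetates and leaves the mesylates in place.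

Step 13
Reactants: 18 amentoflavone 7,4',4'''-trimesylate; 19 prenyl bromide (1-bromo-3-methylbut-2-ene)
Product: 20 7''-O-prenylamentoflavone 7,4',4'''-trimesylate
Conditions: K2CO3 (1.2 equiv), acetone, 40 °C
Reagents that add atoms: none
Why: Williamson O-alkylation takes only the acidic, unchelated 7''-OH, since both 5-OH groups are hydrogen-bonded to their C4 carbonyls (the usual selectivity of 5,7-dihydroxyflavones), the carbonate is used up by that one phenol so that nothing basic enough to attack the mesylates remains, and a sulfonyl group on O4' cannot migrate across the axis.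

Step 14
Reactants: 20 7''-O-prenylamentoflavone 7,4',4'''-trimesylate
Product: 21 7''-O-prenylamentoflavone (target)
Conditions: NaOH (1 M aq, 10 equiv), THF, 0 °C to rt, argon; then 1 M HCl to pH 5
Reagents that add atoms: none
Why: Alkaline S–O cleavage of aryl methanesulfonates (E1cB type) is fast here because all three phenoxides are good leaving groups conjugated with a pyranone, while early deprotonation of the 5-OH groups deactivates C2 towards hydroxide, the absence of methanol avoids a methylating by-product, and the prenyl ether is stable to base.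

Compound list
1 | 2,4-dihydroxyacetophenone | CC(=O)c1ccc(O)cc1O | starting material
2 | 1-(2,4-dihydroxy-3-iodophenyl)ethanone | CC(=O)c1ccc(O)c(I)c1O | intermediate
3 | 1-(2-hydroxy-3-iodo-4-isopropoxyphenyl)ethanone | CC(=O)c1ccc(OC(C)C)c(I)c1O | intermediate
4 | 4-(benzyloxy)benzaldehyde | O=Cc1ccc(OCc2ccccc2)cc1 | starting material
5 | (E)-3-[4-(benzyloxy)phenyl]-1-(2-hydroxy-3-iodo-4-isopropoxyphenyl)prop-2-en-1-one | CC(C)Oc1ccc(C(=O)/C=C/c2ccc(OCc3ccccc3)cc2)c(O)c1I | intermediate
6 | 4'-benzyloxy-8-iodo-7-isopropoxyflavone | CC(C)Oc1ccc2c(=O)cc(-c3ccc(OCc4ccccc4)cc3)oc2c1I | intermediate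
7 | 1-[4-(benzyloxy)-2-hydroxyphenyl]ethanone | CC(=O)c1ccc(OCc2ccccc2)cc1O | starting material
8 | 4-(benzyloxy)-3-bromobenzaldehyde | O=Cc1ccc(OCc2ccccc2)c(Br)c1 | starting material
9 | (E)-3-[4-(benzyloxy)-3-bromophenyl]-1-[4-(benzyloxy)-2-hydroxyphenyl]prop-2-en-1-one | O=C(/C=C/c1ccc(OCc2ccccc2)c(Br)c1)c1ccc(OCc2ccccc2)cc1O | intermediate
10 | 7,4'-bis(benzyloxy)-3'-bromoflavone | O=c1cc(-c2ccc(OCc3ccccc3)c(Br)c2)oc2cc(OCc3ccccc3)ccc12 | intermediate
11 | 7,4'-bis(benzyloxy)-3'-(4,4,5,5-tetramethyl-1,3,2-dioxaborolan-2-yl)flavone | O=c1cc(-c2ccc(OCc3ccccc3)c(B3OC(C)(C)C(C)(C)O3)c2)oc2cc(OCc3ccccc3)ccc12 | intermediate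
12 | 7,4',4'''-tri-O-benzyl-7''-O-isopropyl-5,5''-dideoxyamentoflavone | CC(C)Oc1ccc2c(=O)cc(-c3ccc(OCc4ccccc4)cc3)oc2c1-c1cc(-c2cc(=O)c3ccc(OCc4ccccc4)cc3o2)ccc1OCc1ccccc1 | intermediate
13 | 7''-O-isopropyl-5,5''-dideoxyamentoflavone | CC(C)Oc1ccc2c(=O)cc(-c3ccc(O)cc3)oc2c1-c1cc(-c2cc(=O)c3ccc(O)cc3o2)ccc1O | intermediate
14 | 7''-O-isopropyl-5,5''-dideoxyamentoflavone 7,4',4'''-trimesylate | CC(C)Oc1ccc2c(=O)cc(-c3ccc(OS(C)(=O)=O)cc3)oc2c1-c1cc(-c2cc(=O)c3ccc(OS(C)(=O)=O)cc3o2)ccc1OS(C)(=O)=O | intermediate
15 | 5,5''-dideoxyamentoflavone 7,4',4'''-trimesylate, 7''-OH free (key-step precursor) | Oc1ccc2c(=O)cc(-c3ccc(OS(C)(=O)=O)cc3)oc2c1-c1cc(-c2cc(=O)c3ccc(OS(C)(=O)=O)cc3o2)ccc1OS(C)(=O)=O | intermediate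
16 | 7''-O-trifluoroacetate of 15 (not isolated) | O=C(Oc1ccc2c(=O)cc(-c3ccc(OS(C)(=O)=O)cc3)oc2c1-c1cc(-c2cc(=O)c3ccc(OS(C)(=O)=O)cc3o2)ccc1OS(C)(=O)=O)C(F)(F)F | intermediate
17 | amentoflavone 7,4',4'''-trimesylate 5,5'',7''-tris(trifluoroacetate) (not isolated) | O=C(Oc1cc(OC(=O)C(F)(F)F)c2c(=O)cc(-c3ccc(OS(C)(=O)=O)cc3)oc2c1-c1cc(-c2cc(=O)c3c(OC(=O)C(F)(F)F)cc(OS(C)(=O)=O)cc3o2)ccc1OS(C)(=O)=O)C(F)(F)F | intermediate
18 | amentoflavone 7,4',4'''-trimesylate, 5-, 5''- and 7''-OH free (key-step product) | Oc1cc(O)c2c(=O)cc(-c3ccc(OS(C)(=O)=O)cc3)oc2c1-c1cc(-c2cc(=O)c3c(O)cc(OS(C)(=O)=O)cc3o2)ccc1OS(C)(=O)=O | intermediate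
19 | prenyl bromide (1-bromo-3-methylbut-2-ene) | CC(C)=CCBr | starting material
20 | 7''-O-prenylamentoflavone 7,4',4'''-trimesylate | CC(C)=CCOc1cc(O)c2c(=O)cc(-c3ccc(OS(C)(=O)=O)cc3)oc2c1-c1cc(-c2cc(=O)c3c(O)cc(OS(C)(=O)=O)cc3o2)ccc1OS(C)(=O)=O | intermediate
21 | 7''-O-prenylamentoflavone | CC(C)=CCOc1cc(O)c2c(=O)cc(-c3ccc(O)cc3)oc2c1-c1cc(-c2cc(=O)c3c(O)cc(O)cc3o2)ccc1O | target

Total step count: 14.
Longest linear sequence: 11 steps (steps 1–4 and 8–14, from 1 to 21). The branch through steps 5–7 joins at step 8.

Steps most likely to fail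

Step 12.
- What may go wrong: the reaction may stall after the first oxygenation, the many Lewis-basic oxygens may tie up the catalyst, or the hot acidic oxidant may degrade the substrate before both C–H bonds have reacted.
- Fallback: it sets out from 14 and comes back at 18. It replaces direct C–O formation by C–B formation followed by oxidation, with neither acid nor hypervalent iodine.
- Carbonyl-directed iridium-catalysed C–H borylation, a reaction type known for aryl ketones ([Ir(OMe)(cod)]2, AsPh3, B2pin2, 1,4-dioxane, 110 °C), should give the 5,5''-bis(pinacolboronate) F1.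
- Every aromatic C–H of 14 has at least one ortho neighbour, so undirected borylation finds no easy site.
- NaBO3·4H2O in THF–H2O at rt oxidises both C–B bonds to the 5,5''-dihydroxy 7''-isopropyl ether F2.
- BCl3 as in step 11 then frees O7'' and delivers 18.

Step 8.
- What may go wrong: transmetalation at the triply ortho-substituted axis may be slow, and the two flavone partners may dissolve poorly. Protodeboronation and hydrodeiodination could then outrun the coupling.
- Fallback: it sets out from 8 and 6 and comes back at 12. A small partner is coupled first and flavone 1 is grown afterwards.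
- Miyaura borylation of 8 under the conditions of step 7 gives 4-(benzyloxy)-3-(pinacolboryl)benzaldehyde F3, which is soluble and can be used in large excess.
- Suzuki–Miyaura coupling of that boronate with 6 gives the 8-(2-benzyloxy-5-formylphenyl)flavone F4.
- This aldehyde has no enolisable ketone. Claisen–Schmidt condensation with 7 (KOH, EtOH–THF, rt) can therefore only cross-condense, to the flavone-bearing chalcone F5.
- A ring C that opened in base could only reclose to the same isomer, because flavone 2 has no O5.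
- I2 (10 mol %) in DMSO at 120 °C then closes flavone 1 and gives 12.

Step 14.
- What may go wrong: hydroxide may add to C2 and open ring C of flavone 2, and reclosure through O5 would move the aryl group from C8 to C6. Cleavage at the hindered O4' may also stay incomplete.
- Fallback: it sets out from 13 and comes back at 21. It changes the caps to carboxylates, which leave under far milder conditions.
- Pivaloyl chloride, Et3N and DMAP in CH2Cl2 give the 7''-isopropyl ether tripivalate F6, and BCl3 frees O7'' to give the 7''-hydroxy tripivalate F7.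
- The oxygenation of step 12 then runs through the mono(trifluoroacetate) tripivalate F8 and the tris(trifluoroacetate) tripivalate F9 to the 5,5'',7''-triol tripivalate F10.
- Prenylation is done under Mitsunobu conditions (3-methylbut-2-en-1-ol, PPh3, DIAD, THF, 0 °C). No phenoxide then lingers that could pull the pivaloyl group from O4' across the axis, and the product is the 7''-O-prenyl tripivalate F11.
- K2CO3 in MeOH at rt removes the three pivalates by transesterification and gives 21.

Further compounds
F1 | step 12 | 7''-O-isopropyl-5,5''-bis(4,4,5,5-tetramethyl-1,3,2-dioxaborolan-2-yl)-5,5''-dideoxyamentoflavone 7,4',4'''-trimesylate | CC(C)Oc1cc(B4OC(C)(C)C(C)(C)O4)c2c(=O)cc(-c3ccc(OS(C)(=O)=O)cc3)oc2c1-c1cc(-c2cc(=O)c3c(B4OC(C)(C)C(C)(C)O4)cc(OS(C)(=O)=O)cc3o2)ccc1OS(C)(=O)=O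
F2 | step 12 | 7''-O-isopropylamentoflavone 7,4',4'''-trimesylate | CC(C)Oc1cc(O)c2c(=O)cc(-c3ccc(OS(C)(=O)=O)cc3)oc2c1-c1cc(-c2cc(=O)c3c(O)cc(OS(C)(=O)=O)cc3o2)ccc1OS(C)(=O)=O
F3 | step 8 | 4-(benzyloxy)-3-(4,4,5,5-tetramethyl-1,3,2-dioxaborolan-2-yl)benzaldehyde | O=Cc1ccc(OCc2ccccc2)c(B2OC(C)(C)C(C)(C)O2)c1
F4 | step 8 | 4'-benzyloxy-8-(2-benzyloxy-5-formylphenyl)-7-isopropoxyflavone | CC(C)Oc1ccc2c(=O)cc(-c3ccc(OCc4ccccc4)cc3)oc2c1-c1cc(C=O)ccc1OCc1ccccc1
F5 | step 8 | (E)-chalcone from F4 and 7 | CC(C)Oc1ccc2c(=O)cc(-c3ccc(OCc4ccccc4)cc3)oc2c1-c1cc(/C=C/C(=O)c2ccc(OCc3ccccc3)cc2O)ccc1OCc1ccccc1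
F6 | step 14 | 7''-O-isopropyl-5,5''-dideoxyamentoflavone 7,4',4'''-tripivalate | CC(C)Oc1ccc2c(=O)cc(-c3ccc(OC(=O)C(C)(C)C)cc3)oc2c1-c1cc(-c2cc(=O)c3ccc(OC(=O)C(C)(C)C)cc3o2)ccc1OC(=O)C(C)(C)C
F7 | step 14 | 5,5''-dideoxyamentoflavone 7,4',4'''-tripivalate (7''-OH free) | Oc1ccc2c(=O)cc(-c3ccc(OC(=O)C(C)(C)C)cc3)oc2c1-c1cc(-c2cc(=O)c3ccc(OC(=O)C(C)(C)C)cc3o2)ccc1OC(=O)C(C)(C)C
F8 | step 14 | 7''-O-trifluoroacetate of F7 | O=C(Oc1ccc2c(=O)cc(-c3ccc(OC(=O)C(C)(C)C)cc3)oc2c1-c1cc(-c2cc(=O)c3ccc(OC(=O)C(C)(C)C)cc3o2)ccc1OC(=O)C(C)(C)C)C(F)(F)F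
F9 | step 14 | amentoflavone 7,4',4'''-tripivalate 5,5'',7''-tris(trifluoroacetate) | O=C(Oc1cc(OC(=O)C(F)(F)F)c2c(=O)cc(-c3ccc(OC(=O)C(C)(C)C)cc3)oc2c1-c1cc(-c2cc(=O)c3c(OC(=O)C(F)(F)F)cc(OC(=O)C(C)(C)C)cc3o2)ccc1OC(=O)C(C)(C)C)C(F)(F)F
F10 | step 14 | amentoflavone 7,4',4'''-tripivalate | Oc1cc(O)c2c(=O)cc(-c3ccc(OC(=O)C(C)(C)C)cc3)oc2c1-c1cc(-c2cc(=O)c3c(O)cc(OC(=O)C(C)(C)C)cc3o2)ccc1OC(=O)C(C)(C)C
F11 | step 14 | 7''-O-prenylamentoflavone 7,4',4'''-tripivalate | CC(C)=CCOc1cc(O)c2c(=O)cc(-c3ccc(OC(=O)C(C)(C)C)cc3)oc2c1-c1cc(-c2cc(=O)c3c(O)cc(OC(=O)C(C)(C)C)cc3o2)ccc1OC(=O)C(C)(C)C
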